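## Retrosynthetic overview

1. Target 21 ⇐ epoxy alcohol 20 (oxidation) ⇐ allylic alcohol 19; the oxirane is the last ring formed, by hydroxyl-directed epoxidation of the ring alkene.
2. 19 ⇐ enone 18 (1,2-reduction) ⇐ ketol 15 (desilylation, double senecioylation).
3. 15 ⇐ acyclic (3Z,6Z)-2-oxo-trienal 14; the six-membered ring is formed first, by a catalytic asymmetric carbonyl-ene closure of C1–C6 with loss of H from C14 (the farnesyl → bisabolyl → 7(14)-ene pattern).
4. 14 ⇐ diol 13 ⇐ acetonide 12 ⇐ one-pot double Z-selective Wittig of a propane-1,3-diyl bis-ylide with the α-alkoxy ketones 6 and 9.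
5. 6 ⇐ methyl (R)-glycidate + isobutenyl Grignard reagent; 9 ⇐ methyl (R)-glycerate acetonide.

Assumption: positions in the text use farnesane numbering (C1 aldehyde/carbinol carbon, C2 ketone carbon, C3 with methyl C15, C6 the ring CH carrying the side chain, C7 with methyl/methylene C14, C8 the oxygenated side-chain carbon), compound names keep their own locants, and the copper catalyst is taken to select the aldehyde face as it does for glyoxylate esters and to override the remote C8 centre.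

## Route

Step 1
Reactants: 1 methyl (2R)-oxirane-2-carboxylate; 2 (2-methylprop-1-en-1-yl)magnesium bromide
Product: 3 methyl (2R)-2-hydroxy-5-methylhex-4-enoate
Conditions: 2 (1.3 equiv), CuI (10 mol%), THF, −40 °C; aq. NH4Cl
Reagents that add atoms: none
Why: Copper-catalysed SN2 opening of the glycidic ester at the unsubstituted CH2 (cuprate epoxide opening) leaves the oxygen-bearing carbon untouched, so the (R) centre that becomes C8 comes from the starting material.

Step 2
Reactants: 3 methyl (2R)-2-hydroxy-5-methylhex-4-enoate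
Product: 4 methyl (2R)-2-[(tert-butyldimethylsilyl)oxy]-5-methylhex-4-enoate
Conditions: TBSCl, imidazole, DMF, rt
Reagents that add atoms: tert-butyldimethylsilyl chloride, CC(C)(C)[Si](C)(C)Cl
Why: Standard silyl ether protection of the secondary alcohol, needed because this oxygen must survive Grignard reagents, ylides and a later diol oxidation.

Step 3
Reactants: 4 methyl (2R)-2-[(tert-butyldimethylsilyl)oxy]-5-methylhex-4-enoate
Product: 6 (3R)-3-[(tert-butyldimethylsilyl)oxy]-6-methylhept-5-en-2-one, via Weinreb amide 5 (not isolated)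
Conditions: MeNH(OMe)·HCl, iPrMgCl, THF, −20 °C; then MeMgBr, 0 °C; aq. NH4Cl
Reagents that add atoms: methylmagnesium bromide, C[Mg]Br; N,O-dimethylhydroxylamine hydrochloride, CNOC.Cl (its N(OMe)Me group is carried only by 5)
Why: One-pot Weinreb ketone synthesis, in which the chelated tetrahedral adduct of the N-methoxy-N-methylamide stops the Grignard addition at the methyl ketone and the α-silyloxy centre is not enolised at or below 0 °C.

Step 4
Reactants: 7 methyl (4R)-2,2-dimethyl-1,3-dioxolane-4-carboxylate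
Product: 9 1-[(4R)-2,2-dimethyl-1,3-dioxolan-4-yl]ethan-1-one, via Weinreb amide 8 (not isolated)
Conditions: MeNH(OMe)·HCl, iPrMgCl, THF, −20 °C; then MeMgBr, 0 °C; aq. NH4Cl
Reagents that add atoms: methylmagnesium bromide, C[Mg]Br; N,O-dimethylhydroxylamine hydrochloride, CNOC.Cl (its N(OMe)Me group is carried only by 8)
Why: The same one-pot Weinreb ketone synthesis gives the α,β-dialkoxy methyl ketone that supplies C1–C3 and C15; its stereocentre is later oxidised away, so partial epimerisation would not matter.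

Step 5
Reactants: 10 propane-1,3-diylbis(triphenylphosphonium) dibromide; 6 (3R)-3-[(tert-butyldimethylsilyl)oxy]-6-methylhept-5-en-2-one; 9 1-[(4R)-2,2-dimethyl-1,3-dioxolan-4-yl]ethan-1-one
Product: 12 (4S)-4-[(2Z,5Z,7R)-7-[(tert-butyldimethylsilyl)oxy]-6,10-dimethylundeca-2,5,9-trien-2-yl]-2,2-dimethyl-1,3-dioxolane, via homoallylic phosphonium bromide 11 (not isolated)
Conditions: 10 (1.2 equiv), KN(SiMe3)2 (1.2 equiv), THF, −78 °C; 6, −78 → 0 °C; KN(SiMe3)2 (1.2 equiv), −78 °C; 9 (1.5 equiv), −78 °C → rt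
Reagents that add atoms: none
Why: Sequential Wittig olefination with a three-carbon bis-ylide linchpin, relying on the kinetic Z-selectivity of unstabilised ylides with α-alkoxy ketones (oxygenated carbon cis to the ylide chain), sets the 3Z and 6Z trisubstituted alkenes and forms no new stereocentre.

Step 6
Reactants: 12 (4S)-4-[(2Z,5Z,7R)-7-[(tert-butyldimethylsilyl)oxy]-6,10-dimethylundeca-2,5,9-trien-2-yl]-2,2-dimethyl-1,3-dioxolane
Product: 13 (2S,3Z,6Z,8R)-8-[(tert-butyldimethylsilyl)oxy]-3,7,11-trimethyldodeca-3,6,10-triene-1,2-diol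
Conditions: AcOH/H2O 4:1, rt
Reagents that add atoms: none
Why: Acid-catalysed hydrolysis of a terminal isopropylidene acetal (acetonide deprotection) is much faster than cleavage of the secondary TBS ether and does not move the skipped diene.

Step 7
Reactants: 13 (2S,3Z,6Z,8R)-8-[(tert-butyldimethylsilyl)oxy]-3,7,11-trimethyldodeca-3,6,10-triene-1,2-diol
Product: 14 (3Z,6Z,8R)-8-[(tert-butyldimethylsilyl)oxy]-3,7,11-trimethyl-2-oxododeca-3,6,10-trienal
Conditions: (COCl)2, DMSO, CH2Cl2, −78 °C; Et3N, −78 → −40 °C; pH 7 buffer; crude 14 used at once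
Reagents that add atoms: none
Why: Swern oxidation takes a 1,2-diol to the 1,2-dicarbonyl without C–C cleavage and at a temperature where the Z-enone and the skipped diene should not isomerise; the C2 stereocentre is removed on purpose.

Step 8
Reactants: 14 (3Z,6Z,8R)-8-[(tert-butyldimethylsilyl)oxy]-3,7,11-trimethyl-2-oxododeca-3,6,10-trienal
Product: 15 (5S,6S)-5-[(3R)-3-[(tert-butyldimethylsilyl)oxy]-6-methylhepta-1,5-dien-2-yl]-6-hydroxy-2-methylcyclohex-2-en-1-one
Conditions: [Cu((S,S)-tBu-box)](SbF6)2 (10 mol%; tBu-box = 2,2'-(propane-2,2-diyl)bis[(4S)-4-tert-butyl-4,5-dihydro-1,3-oxazole]), 4 Å MS, CH2Cl2 (0.01 M), −40 → 0 °C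
Reagents that add atoms: none
Why: Proposed new method: an intramolecular carbonyl-ene reaction of a 2-oxo-aldehyde under chiral bis(oxazoline)–copper catalysis, in which the 1,2-dicarbonyl chelates the divalent copper centre as glyoxylate esters do, so the C6=C7 alkene should add to the same aldehyde face as in the catalytic glyoxylate-ene reaction (S at C1) through a chair-like transition state with C1–O and C7 equatorial (C1/C6 trans), while the C14 methyl, which in the 6Z alkene lies trans to C5 and next to the aldehyde oxygen, gives up its hydrogen to leave the 7(14)-methylene group; the closest known reactions are the bis(oxazoline)–copper glyoxylate-ene reaction and the copper-catalysed intramolecular carbonyl-ene cyclisation of unsaturated α-keto esters, and the step retraces the C1–C6 closure of a farnesyl chain with loss of H-14 from the bisabolyl cation.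

Step 9
Reactants: 15 (5S,6S)-5-[(3R)-3-[(tert-butyldimethylsilyl)oxy]-6-methylhepta-1,5-dien-2-yl]-6-hydroxy-2-methylcyclohex-2-en-1-one
Product: 16 (5S,6S)-6-hydroxy-5-[(3R)-3-hydroxy-6-methylhepta-1,5-dien-2-yl]-2-methylcyclohex-2-en-1-one
Conditions: HF·pyridine, pyridine, THF, 0 °C → rt
Reagents that add atoms: none
Why: Fluoride-mediated desilylation under non-basic conditions spares the base-sensitive α-ketol and the enone.

Step 10
Reactants: 16 (5S,6S)-6-hydroxy-5-[(3R)-3-hydroxy-6-methylhepta-1,5-dien-2-yl]-2-methylcyclohex-2-en-1-one; 17 3-methylbut-2-enoyl chloride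
Product: 18 (1S,6S)-3-methyl-6-[(3R)-6-methyl-3-[(3-methylbut-2-enoyl)oxy]hepta-1,5-dien-2-yl]-2-oxocyclohex-3-en-1-yl 3-methylbut-2-enoate
Conditions: 17 (3 equiv), pyridine, DMAP (cat.), CH2Cl2, 0 °C → rt
Reagents that add atoms: none
Why: DMAP-catalysed esterification of both secondary alcohols in one operation, with pyridine rather than a trialkylamine to avoid deconjugation of the senecioyl group through its vinylketene; the trans (diequatorial) ketol ester is also the more stable epimer.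

Step 11
Reactants: 18 (1S,6S)-3-methyl-6-[(3R)-6-methyl-3-[(3-methylbut-2-enoyl)oxy]hepta-1,5-dien-2-yl]-2-oxocyclohex-3-en-1-yl 3-methylbut-2-enoate
Product: 19 (1S,2S,6S)-2-hydroxy-3-methyl-6-[(3R)-6-methyl-3-[(3-methylbut-2-enoyl)oxy]hepta-1,5-dien-2-yl]cyclohex-3-en-1-yl 3-methylbut-2-enoate
Conditions: NaBH4, CeCl3·7H2O, MeOH, −78 °C
Reagents that add atoms: none
Why: Luche reduction delivers hydride 1,2 and axially to the enone carbonyl, giving the equatorial allylic alcohol cis to the C6 side chain and trans to the neighbouring ester (the carvone → cis-carveol precedent), and leaves the esters alone at −78 °C.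

Step 12
Reactants: 19 (1S,2S,6S)-2-hydroxy-3-methyl-6-[(3R)-6-methyl-3-[(3-methylbut-2-enoyl)oxy]hepta-1,5-dien-2-yl]cyclohex-3-en-1-yl 3-methylbut-2-enoate
Product: 20 (1R,2R,3S,4S,6S)-2-hydroxy-1-methyl-4-[(3R)-6-methyl-3-[(3-methylbut-2-enoyl)oxy]hepta-1,5-dien-2-yl]-7-oxabicyclo[4.1.0]heptan-3-yl 3-methylbut-2-enoate
Conditions: VO(acac)2 (5 mol%), tBuOOH (1.5 equiv), CH2Cl2, 0 °C → rt
Reagents that add atoms: tert-butyl hydroperoxide, CC(C)(C)OO
Why: Vanadium-catalysed hydroxyl-directed epoxidation puts the oxygen on the ring alkene from the face of the allylic OH, i.e. cis to the side chain and trans to the ring ester, which sets both oxirane carbons and leaves the isolated and ester-conjugated alkenes untouched.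

Step 13
Reactants: 20 (1R,2R,3S,4S,6S)-2-hydroxy-1-methyl-4-[(3R)-6-methyl-3-[(3-methylbut-2-enoyl)oxy]hepta-1,5-dien-2-yl]-7-oxabicyclo[4.1.0]heptan-3-yl 3-methylbut-2-enoate
Product: 21 (1S,3S,4S,6S)-1-methyl-4-[(3R)-6-methyl-3-[(3-methylbut-2-enoyl)oxy]hepta-1,5-dien-2-yl]-2-oxo-7-oxabicyclo[4.1.0]heptan-3-yl 3-methylbut-2-enoate
Conditions: Dess–Martin periodinane, NaHCO3, CH2Cl2, 0 °C → rt
Reagents that add atoms: none
Why: Dess–Martin oxidation of the secondary alcohol under buffered, non-epimerising conditions gives the epoxy ketone, which is the target.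

## Compound list

1 | methyl (2R)-oxirane-2-carboxylate | COC(=O)[C@H]1CO1 | starting material
2 | (2-methylprop-1-en-1-yl)magnesium bromide | CC(C)=C[Mg]Br | starting material
3 | methyl (2R)-2-hydroxy-5-methylhex-4-enoate | COC(=O)[C@@H](CC=C(C)C)O | intermediate
4 | methyl (2R)-2-[(tert-butyldimethylsilyl)oxy]-5-methylhex-4-enoate | COC(=O)[C@@H](CC=C(C)C)O[Si](C)(C)C(C)(C)C | intermediate
5 | (2R)-2-[(tert-butyldimethylsilyl)oxy]-N-methoxy-N,5-dimethylhex-4-enamide | CON(C)C(=O)[C@@H](CC=C(C)C)O[Si](C)(C)C(C)(C)C | intermediate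
6 | (3R)-3-[(tert-butyldimethylsilyl)oxy]-6-methylhept-5-en-2-one | CC(=O)[C@@H](CC=C(C)C)O[Si](C)(C)C(C)(C)C | intermediate
7 | methyl (4R)-2,2-dimethyl-1,3-dioxolane-4-carboxylate | COC(=O)[C@H]1COC(C)(C)O1 | starting material
8 | (4R)-N-methoxy-N,2,2-trimethyl-1,3-dioxolane-4-carboxamide | CON(C)C(=O)[C@H]1COC(C)(C)O1 | intermediate
9 | 1-[(4R)-2,2-dimethyl-1,3-dioxolan-4-yl]ethan-1-one | CC(=O)[C@H]1COC(C)(C)O1 | intermediate
10 | propane-1,3-diylbis(triphenylphosphonium) dibromide | [Br-].[Br-].c1ccccc1[P+](c1ccccc1)(c1ccccc1)CCC[P+](c1ccccc1)(c1ccccc1)c1ccccc1 | starting material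
11 | [(3Z,5R)-5-[(tert-butyldimethylsilyl)oxy]-4,8-dimethylnona-3,7-dien-1-yl]triphenylphosphonium bromide | CC(C)=CC[C@@H](O[Si](C)(C)C(C)(C)C)/C(C)=C\CC[P+](c1ccccc1)(c1ccccc1)c1ccccc1.[Br-] | intermediate
12 | (4S)-4-[(2Z,5Z,7R)-7-[(tert-butyldimethylsilyl)oxy]-6,10-dimethylundeca-2,5,9-trien-2-yl]-2,2-dimethyl-1,3-dioxolane | CC1(C)OC[C@@H](O1)/C(C)=C\C/C=C(/C)[C@@H](CC=C(C)C)O[Si](C)(C)C(C)(C)C | intermediate
13 | (2S,3Z,6Z,8R)-8-[(tert-butyldimethylsilyl)oxy]-3,7,11-trimethyldodeca-3,6,10-triene-1,2-diol | OC[C@@H](O)/C(C)=C\C/C=C(/C)[C@@H](CC=C(C)C)O[Si](C)(C)C(C)(C)C | intermediate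
14 | (3Z,6Z,8R)-8-[(tert-butyldimethylsilyl)oxy]-3,7,11-trimethyl-2-oxododeca-3,6,10-trienal | O=CC(=O)/C(C)=C\C/C=C(/C)[C@@H](CC=C(C)C)O[Si](C)(C)C(C)(C)C | intermediate
15 | (5S,6S)-5-[(3R)-3-[(tert-butyldimethylsilyl)oxy]-6-methylhepta-1,5-dien-2-yl]-6-hydroxy-2-methylcyclohex-2-en-1-one | C=C([C@@H](CC=C(C)C)O[Si](C)(C)C(C)(C)C)[C@@H]1CC=C(C)C(=O)[C@H]1O | intermediate
16 | (5S,6S)-6-hydroxy-5-[(3R)-3-hydroxy-6-methylhepta-1,5-dien-2-yl]-2-methylcyclohex-2-en-1-one | C=C([C@@H](CC=C(C)C)O)[C@@H]1CC=C(C)C(=O)[C@H]1O | intermediate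
17 | 3-methylbut-2-enoyl chloride | CC(C)=CC(=O)Cl | starting material
18 | (1S,6S)-3-methyl-6-[(3R)-6-methyl-3-[(3-methylbut-2-enoyl)oxy]hepta-1,5-dien-2-yl]-2-oxocyclohex-3-en-1-yl 3-methylbut-2-enoate | C=C([C@@H](CC=C(C)C)OC(=O)C=C(C)C)[C@@H]1CC=C(C)C(=O)[C@H]1OC(=O)C=C(C)C | intermediate
19 | (1S,2S,6S)-2-hydroxy-3-methyl-6-[(3R)-6-methyl-3-[(3-methylbut-2-enoyl)oxy]hepta-1,5-dien-2-yl]cyclohex-3-en-1-yl 3-methylbut-2-enoate | C=C([C@@H](CC=C(C)C)OC(=O)C=C(C)C)[C@@H]1CC=C(C)[C@H](O)[C@H]1OC(=O)C=C(C)C | intermediate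
20 | (1R,2R,3S,4S,6S)-2-hydroxy-1-methyl-4-[(3R)-6-methyl-3-[(3-methylbut-2-enoyl)oxy]hepta-1,5-dien-2-yl]-7-oxabicyclo[4.1.0]heptan-3-yl 3-methylbut-2-enoate | C=C([C@@H](CC=C(C)C)OC(=O)C=C(C)C)[C@@H]1C[C@@H]2O[C@]2(C)[C@H](O)[C@H]1OC(=O)C=C(C)C | intermediate
21 | (1S,3S,4S,6S)-1-methyl-4-[(3R)-6-methyl-3-[(3-methylbut-2-enoyl)oxy]hepta-1,5-dien-2-yl]-2-oxo-7-oxabicyclo[4.1.0]heptan-3-yl 3-methylbut-2-enoate | C=C([C@@H](CC=C(C)C)OC(=O)C=C(C)C)[C@@H]1C[C@@H]2O[C@]2(C)C(=O)[C@H]1OC(=O)C=C(C)C | target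

## Step count and weak points

Total steps: 13. Longest linear sequence: 12 (steps 1, 2, 3, 5, 6, 7, 8, 9, 10, 11, 12, 13).

Most likely to fail, 1: step 8. The cyclisation is unprecedented for a 2-oxo-aldehyde; the ketone carbonyl could compete as enophile, the catalyst could be mismatched with the C8 centre, and an uncatalysed background ene reaction would erode selectivity. The fallback closes the ring under substrate control at the alcohol oxidation level of C2, without the keto-aldehyde and without a chiral catalyst; it sets out from 13 and returns at 15. Diol 13 is bis-silylated (Et3SiCl, imidazole, CH2Cl2) to (2S,3Z,6Z,8R)-8-[(tert-butyldimethylsilyl)oxy]-3,7,11-trimethyl-1,2-bis[(triethylsilyl)oxy]dodeca-3,6,10-triene F6. Swern conditions cleave and oxidise only the primary triethylsilyl ether and give (2S,3Z,6Z,8R)-8-[(tert-butyldimethylsilyl)oxy]-3,7,11-trimethyl-2-[(triethylsilyl)oxy]dodeca-3,6,10-trienal F7. Me2AlCl (CH2Cl2, −78 °C) promotes the carbonyl-ene closure through an all-equatorial chair in which the C2–O bond is anti to the incoming alkene, so the (2S) centre fixes C1 and C6, giving (1S,2S,6S)-6-[(3R)-3-[(tert-butyldimethylsilyl)oxy]-6-methylhepta-1,5-dien-2-yl]-3-methyl-2-[(triethylsilyl)oxy]cyclohex-3-en-1-ol F8. PPTS in MeOH at 0 °C removes only the triethylsilyl group to give (1S,2S,6S)-6-[(3R)-3-[(tert-butyldimethylsilyl)oxy]-6-methylhepta-1,5-dien-2-yl]-3-methylcyclohex-3-ene-1,2-diol F9, and MnO2 oxidises only its allylic alcohol to give 15.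

Most likely to fail, 2: step 5. The one-pot use of a bis-ylide with two different, enolisable ketones can give symmetrical dienes, incomplete second olefination or eroded Z-selectivity. The fallback builds the two alkenes one at a time with a mono-functional three-carbon ylide; it sets out from 6 and returns at 12. Ketone 6 is olefinated with the ylide of [3-(tert-butyldimethylsilyloxy)propyl]triphenylphosphonium bromide (KN(SiMe3)2, THF, −78 °C) to give (3Z,5R)-1,5-bis[(tert-butyldimethylsilyl)oxy]-4,8-dimethylnona-3,7-diene F1. The primary silyl ether alone is cleaved (HF·pyridine, pyridine, THF, 0 °C) to (3Z,5R)-5-[(tert-butyldimethylsilyl)oxy]-4,8-dimethylnona-3,7-dien-1-ol F2. I2, PPh3 and imidazole give (3Z,5R)-5-[(tert-butyldimethylsilyl)oxy]-1-iodo-4,8-dimethylnona-3,7-diene F3, and PPh3 in MeCN at 80 °C gives [(3Z,5R)-5-[(tert-butyldimethylsilyl)oxy]-4,8-dimethylnona-3,7-dien-1-yl]triphenylphosphonium iodide F4. Deprotonation with NaN(SiMe3)2 and addition of 9 at −78 °C then gives 12.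

Most likely to fail, 3: step 7. The Z-configured, skipped 2-oxo-enal can isomerise (Z to E, or into conjugation) under the amine base, or hydrate and cyclise without control before the catalyst is added. The fallback oxidises the two hydroxyls one after the other under neutral conditions; it sets out from 13 and returns at 14. MnO2 (CH2Cl2, rt) oxidises only the allylic secondary alcohol to (3Z,6Z,8R)-8-[(tert-butyldimethylsilyl)oxy]-1-hydroxy-3,7,11-trimethyldodeca-3,6,10-trien-2-one F5, and catalytic Cu(OAc)2 with air in MeOH takes this α-ketol to 14.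

## Further compounds

F1 | step 5 | (3Z,5R)-1,5-bis[(tert-butyldimethylsilyl)oxy]-4,8-dimethylnona-3,7-diene | CC(C)=CC[C@@H](O[Si](C)(C)C(C)(C)C)/C(C)=C\CCO[Si](C)(C)C(C)(C)C
F2 | step 5 | (3Z,5R)-5-[(tert-butyldimethylsilyl)oxy]-4,8-dimethylnona-3,7-dien-1-ol | CC(C)=CC[C@@H](O[Si](C)(C)C(C)(C)C)/C(C)=C\CCO
F3 | step 5 | (3Z,5R)-5-[(tert-butyldimethylsilyl)oxy]-1-iodo-4,8-dimethylnona-3,7-diene | CC(C)=CC[C@@H](O[Si](C)(C)C(C)(C)C)/C(C)=C\CCI
F4 | step 5 | [(3Z,5R)-5-[(tert-butyldimethylsilyl)oxy]-4,8-dimethylnona-3,7-dien-1-yl]triphenylphosphonium iodide | CC(C)=CC[C@@H](O[Si](C)(C)C(C)(C)C)/C(C)=C\CC[P+](c1ccccc1)(c1ccccc1)c1ccccc1.[I-]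
F5 | step 7 | (3Z,6Z,8R)-8-[(tert-butyldimethylsilyl)oxy]-1-hydroxy-3,7,11-trimethyldodeca-3,6,10-trien-2-one | OCC(=O)/C(C)=C\C/C=C(/C)[C@@H](CC=C(C)C)O[Si](C)(C)C(C)(C)C
F6 | step 8 | (2S,3Z,6Z,8R)-8-[(tert-butyldimethylsilyl)oxy]-3,7,11-trimethyl-1,2-bis[(triethylsilyl)oxy]dodeca-3,6,10-triene | CC[Si](CC)(CC)OC[C@@H](O[Si](CC)(CC)CC)/C(C)=C\C/C=C(/C)[C@@H](CC=C(C)C)O[Si](C)(C)C(C)(C)C
F7 | step 8 | (2S,3Z,6Z,8R)-8-[(tert-butyldimethylsilyl)oxy]-3,7,11-trimethyl-2-[(triethylsilyl)oxy]dodeca-3,6,10-trienal | O=C[C@@H](O[Si](CC)(CC)CC)/C(C)=C\C/C=C(/C)[C@@H](CC=C(C)C)O[Si](C)(C)C(C)(C)C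
F8 | step 8 | (1S,2S,6S)-6-[(3R)-3-[(tert-butyldimethylsilyl)oxy]-6-methylhepta-1,5-dien-2-yl]-3-methyl-2-[(triethylsilyl)oxy]cyclohex-3-en-1-ol | C=C([C@@H](CC=C(C)C)O[Si](C)(C)C(C)(C)C)[C@@H]1CC=C(C)[C@H](O[Si](CC)(CC)CC)[C@H]1O
F9 | step 8 | (1S,2S,6S)-6-[(3R)-3-[(tert-butyldimethylsilyl)oxy]-6-methylhepta-1,5-dien-2-yl]-3-methylcyclohex-3-ene-1,2-diol | C=C([C@@H](CC=C(C)C)O[Si](C)(C)C(C)(C)C)[C@@H]1CC=C(C)[C@H](O)[C@H]1O
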